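**Assumption:** The target as drawn has no stereocentres (it is achiral), so "single enantiomer" is moot. The only geometric element is the E-chalcone intermediate, which is lost on cyclisation. It is a 6-(flavon-3'-yl) flavonol: a 5-deoxy-3,7-dihydroxy-4'-methoxyflavonol linked through its C6 to C3' of apigenin 7,4'-dimethyl ether.

## Retrosynthetic overview
- The last ring formed is the flavone pyranone, by oxidative cyclisation of a 2'-hydroxychalcone (I2/DMSO) made by Claisen–Schmidt condensation.
- The biaryl C6–C3' bond is made by Suzuki coupling of a 6-iodoflavonol with commercial 5-formyl-2-methoxyphenylboronic acid, which carries the future flavone B ring and its aldehyde.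
- The flavonol ring is formed earlier, by Algar–Flynn–Oyamada (AFO) oxidation of a 2'-hydroxychalcone derived from 5'-iodoresacetophenone and anisaldehyde.
- Ring order: flavonol C-ring, then biaryl bond, then flavone C-ring.

## Route

**Step 1**
Reactants: 1 (2',4'-dihydroxyacetophenone)
Product: 2 (1-(2,4-dihydroxy-5-iodophenyl)ethan-1-one)
Conditions: NIS, MeCN, 0 °C → rt, 3 h
Reagents that add atoms: N-iodosuccinimide, O=C1CCC(=O)N1I
Why: Electrophilic aromatic iodination goes at C5, which is para to the 2-OH and ortho to the 4-OH and less hindered than C3. Any 3-iodo isomer is removed by chromatography.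

**Step 2**
Reactants: 2 (iodoacetophenone) + 3 (4-methoxybenzaldehyde)
Product: 4 ((E)-1-(2,4-dihydroxy-5-iodophenyl)-3-(4-methoxyphenyl)prop-2-en-1-one)
Conditions: 50% aq. KOH, EtOH, rt, 48 h, N2; then HCl work-up
Reagents that add atoms: none
Why: Claisen–Schmidt aldol condensation with a non-enolisable aldehyde; dehydration gives the thermodynamic E-enone.

**Step 3**
Reactants: 4 (iodochalcone)
Product: 5 (3,7-dihydroxy-6-iodo-4'-methoxyflavone)
Conditions: 30% H2O2, 2 M NaOH, MeOH, 0 °C → rt, 24 h
Reagents that add atoms: hydrogen peroxide, OO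
Why: Algar–Flynn–Oyamada reaction. Nucleophilic epoxidation of the enone is followed by 6-endo phenoxide opening and oxidation to the flavonol. The transient sp3 centres are destroyed on aromatisation, so there is no stereochemical consequence.

**Step 4**
Reactants: 5 (6-iodoflavonol) + 6 (5-formyl-2-methoxyphenylboronic acid)
Product: 7 (6-(5-formyl-2-methoxyphenyl)-3,7-dihydroxy-4'-methoxyflavone)
Conditions: Pd(PPh3)4 (10 mol%), K2CO3, dioxane/H2O 4:1, 90 °C, 12 h, Ar (boronic acid 1.8 equiv)
Reagents that add atoms: none (the boronic acid is the reactant)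
Why: Suzuki–Miyaura coupling of the aryl iodide with the arylboronic acid. The aldehyde is tolerated by carbonate, and excess boronic acid covers protodeboronation.

**Step 5**
Reactants: 7 (biaryl aldehyde flavonol) + 8 (2',6'-dihydroxy-4'-methoxyacetophenone)
Product: 9 (bis-flavonoid (E)-chalcone)
Conditions: 50% aq. KOH (excess), EtOH, rt, 72 h, N2; then HCl
Reagents that add atoms: none
Why: Claisen–Schmidt condensation. The aldehyde is the only electrophile, and the flavonol has no enolisable ketone, so there is no cross-condensation. Excess base is needed to cover the acidic phenols, and N2 protects the flavonol.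

**Step 6**
Reactants: 9 (chalcone)
Product: 10 (target)
Conditions: I2 (10 mol%), DMSO, 130 °C, 2 h
Reagents that add atoms: none (iodine is catalytic, DMSO is the terminal oxidant)
Why: Oxidative cyclisation of a 2'-hydroxychalcone (I2/DMSO) gives the flavone directly. The 6'-OH becomes the chelated 5-OH, the 4'-OMe becomes 7-OMe, and the flavonol 3-OH and both aryl methyl ethers survive.

## Compound list
1 | 2',4'-dihydroxyacetophenone | CC(=O)c1ccc(O)cc1O | starting material
2 | 1-(2,4-dihydroxy-5-iodophenyl)ethanone | CC(=O)c1cc(I)c(O)cc1O | intermediate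
3 | 4-methoxybenzaldehyde | COc1ccc(C=O)cc1 | starting material
4 | (E)-2',4'-dihydroxy-5'-iodo-4-methoxychalcone | COc1ccc(/C=C/C(=O)c2cc(I)c(O)cc2O)cc1 | intermediate
5 | 3,7-dihydroxy-6-iodo-4'-methoxyflavone | COc1ccc(-c2oc3cc(O)c(I)cc3c(=O)c2O)cc1 | intermediate
6 | 5-formyl-2-methoxyphenylboronic acid | COc1ccc(C=O)cc1B(O)O | starting material
7 | 6-(5-formyl-2-methoxyphenyl)-3,7-dihydroxy-4'-methoxyflavone | COc1ccc(-c2oc3cc(O)c(-c4cc(C=O)ccc4OC)cc3c(=O)c2O)cc1 | intermediate
8 | 2',6'-dihydroxy-4'-methoxyacetophenone | COc1cc(O)c(C(C)=O)c(O)c1 | starting material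
9 | bis-flavonoid (E)-chalcone | COc1ccc(-c2oc3cc(O)c(-c4cc(/C=C/C(=O)c5c(O)cc(OC)cc5O)ccc4OC)cc3c(=O)c2O)cc1 | intermediate
10 | target | COc1ccc(-c2oc3cc(O)c(-c4cc(-c5cc(=O)c6c(O)cc(OC)cc6o5)ccc4OC)cc3c(=O)c2O)cc1 | target

## Totals
- Total steps: 6.
- Longest linear sequence: 6 (1 → 2 → 4 → 5 → 7 → 9 → 10).

## Three steps most likely to fail, with fallbacks
1. **Step 4 (Suzuki on an unprotected ortho-iodophenol flavonol).** Pd poisoning by the 3-OH/4-C=O chelate or protodeboronation could lower yield.
   - Fallback: protect the 3-OH and 7-OH of 5 as MOM ethers, couple, and remove the MOM groups with HCl/MeOH at the end.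
2. **Step 5 (Claisen–Schmidt on a base-sensitive, poly-phenolic flavonol).** Ring opening or oxidation of the flavonol under strong base could dominate.
   - Fallback: switch to the convergent sequence. Make the 3'-bromoflavone from 3-bromo-4-methoxybenzaldehyde and 8 (Claisen–Schmidt, then I2/DMSO), convert it to the 3'-Bpin flavone by Miyaura borylation, and Suzuki-couple it with iodoflavonol 5. This keeps the flavonol away from base and I2.
3. **Step 6 (I2/DMSO on a substrate carrying a flavonol).** Competing C8 iodination of the 7-hydroxyflavonol, or over-oxidation, could occur.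
   - Fallback: use a different mechanism for ring closure. Cyclise the chalcone to the flavanone (NaOAc, EtOH, reflux) and dehydrogenate with Pd(TFA)2/DMSO/O2, or use the convergent route above, in which the flavone ring is formed before the flavonol is present.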